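The pitfall here was to count what the second step makes as Z, for Z trades with Q, and in blue that pair relaxes with a half-life of 1.24 s, far shorter than the 3.0 min of the run.

    X + E → E + J (k1 = 2700 M⁻¹ s⁻¹)
    D + L + J → L + Z (k2 = 610 M⁻² s⁻¹)
    Z ⇌ Q (K3 = 0.75, k3 = 0.24 s⁻¹)

| setting | red | ochre | teal | blue |
|---|---|---|---|---|
| X | 13 mM | 13 mM (fed, over 2.5 min) | 13 mM | 13 mM |
| D | 32.5 mM (in portions, 4, over 2.5 min) | 32.5 mM | 32.5 mM (fed, over 2.5 min) | 32.5 mM |
| E | 13 µM | 13 µM | 13 µM | 13 µM |
| L | 0.65 mM | 0.65 mM | 0.65 mM | 0.65 mM |
| time | 3.0 min | 3.0 min | 3.0 min | 3.0 min |
| remark | first portion at the start, last at 2.5 min | all else is in the flask from the start; the feed brings no volume worth counting | all else is in the flask from the start; the feed brings no volume worth counting | everything together at the start |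

1. which flask leads in amount of Z, in percent of the X charged ("all alike" within 1.5 percentage points) (red / ochre / teal / blue / all alike)
2. how much Z is there at the end, in percent of the X charged: red
3. how much Z is there at the end, in percent of the X charged: ochre
4. how much Z is there at the end, in percent of the X charged: teal
5. how much Z is there at the end, in percent of the X charged: blue

I reckoned blue by hand, where nothing is fed, and built it up one step at a time; the other flasks I did not reckon.

First I took the second step by itself, with X already turned to J and with D and L held at their charges. J then decays as a pseudo-first-order species with time constant τ = 1.29 min, so 90.2% of it has reacted by the end.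

Next I added the first step. X becomes J with time constant θ = 0.475 min, and two time constants in series lower the figure to 84.6%.

Last came the exchange of Z and Q, and its zero of the scale is the even case. With an equilibrium constant of one, Z would hold half of the pair. Here the constant, Q over Z, is 0.75, so the scale tips toward Z. I call s, one over one plus that constant, the Z share of the pair at balance: s = 57.1%.

Multiplying gave 48.3% for blue. I had held D at its charge, though a full turnover of X takes 40.0% of it, so I took that figure as the high side.

The forecast named blue as the leader, with 36.5% for red, 30% for ochre, 37% for teal and 44.5% for blue, a blue figure lower than my 48.3%. Its ground was that “holding back either one costs yield, most of all holding back X”.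

Blue led with 44.5%, against 36.3% for red, 30.2% for ochre and 37.2% for teal. At the end of blue, 22.1% of the X charged still stood as J and 0.18% as X. The remainder, 77.7%, times s gives 44.4% as Z. In ochre at 3.00 min, 6.59% stood as X and 41.2% as J, and the same s gives 29.8% as Z, where the flask held 30.2%.

The constants used here are invented; no experiment stands behind them.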